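**Plan**

1. Ring names: A (dihydroxybenzo ring) and C (pyranone) make up the flavanone, B is the central arene, D is the 2,2-dimethylpyranone fused to B. The retrosynthesis cuts, in this order, three O–benzyl bonds, the bond from C2 of ring C to C6 of ring B, and the C2–C3 bond of ring D.
2. Enabling feature: in ring D, C2 carries O1 and two methyl groups, and the neighbouring ring B carbon C8 carries a free hydroxyl. O1–C2(CH3)2 together with O8 are the atoms of a catechol acetone ketal, and C3–C4(=O) are those of an acetyl group ortho to it. Rings B/D are therefore an isomer of 4-acetyl-2,2-dimethyl-1,3-benzodioxole in which the ketal carbon has moved from oxygen to the acetyl methyl carbon.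
3. Forward: commercial 2,2-dimethyl-1,3-benzodioxole (ring B) is acetylated and brominated. A silyl triflate-triggered isomerization of the ketal then closes ring D and frees O8 in one event, using up the temporary dioxole ring so that no helper remains.
4. The bromide is turned into a boronic acid and joined to 5,7-bis(benzyloxy)chromone (rings A and C preformed) by asymmetric 1,4-addition; hydrogenolysis of three benzyl ethers ends the route.
5. Stereochemistry: the single stereocentre, C2 of ring C (S), is set by the chiral pyridine-oxazoline ligand in the 1,4-addition. Ring D is closed before that, on a fragment with no stereocentre and no second enolizable ketone.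

Key step: step 3

Remark (assumption): the facial sense of the pyridine-oxazoline/palladium arylation of chromones is taken to follow that known for cyclic enones, so the R ligand should give the 2S flavanone; if the sense is reversed on this substrate, the S ligand is used instead.

**Route**

Step 1
Reactants: 1 2,2-dimethyl-1,3-benzodioxole
Product: 4 1-(2,2-dimethyl-1,3-benzodioxol-4-yl)ethanone, via aryllithium 2 (not isolated), via lithium hemiaminal adduct 3 (not isolated)
Conditions: n-BuLi, THF, –10 → 0 °C; then MeC(O)N(OMe)Me, –78 °C → rt; aq. NH4Cl
Reagents that add atoms: N-methoxy-N-methylacetamide, CC(=O)N(C)OC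
Why: Directed ortho-metalation places lithium at C4 next to a ring oxygen, and the Weinreb ketone synthesis holds the acyl adduct as a chelated tetrahedral intermediate until work-up, so the methyl ketone should form without over-addition.

Step 2
Reactants: 4 1-(2,2-dimethyl-1,3-benzodioxol-4-yl)ethanone
Product: 5 1-(6-bromo-2,2-dimethyl-1,3-benzodioxol-4-yl)ethanone
Conditions: NBS, DMF, 0 °C → rt, dark
Reagents that add atoms: N-bromosuccinimide, O=C1CCC(=O)N1Br
Why: Electrophilic aromatic bromination should go to C6, which is para to the ring oxygen on C3a and meta to the acetyl group, whereas C5 and C7 are ortho and para to the acetyl group and deactivated.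

Step 3
Reactants: 5 1-(6-bromo-2,2-dimethyl-1,3-benzodioxol-4-yl)ethanone
Product: 8 6-bromo-8-hydroxy-2,2-dimethylchroman-4-one, via enol silane 6 (not isolated), via aryl silyl ether 7 (not isolated)
Conditions: Et3N (1.1 equiv), TMSOTf (1.1 equiv), CH2Cl2, 0 °C; then TMSOTf (0.3 equiv), 0 °C → rt; then 1 M HCl, THF
Reagents that add atoms: none
Why: Proposed new method: soft enolization (Et3N/TMSOTf) turns the acetyl group into enol silane 6; free TMSOTf then silylates the less hindered ketal oxygen O1 (on C7a, remote from the enol silane), the dioxole opens to an oxocarbenium ion on the isopropylidene carbon that stays bound to O3 (on C3a, beside the enol silane), the enol carbon attacks it to form the CH2–C(CH3)2 bond, and the silyl group on the new carbonyl oxygen returns to triflate, so that dioxole O3 becomes O1 of ring D, dioxole O1 becomes the silylated C8 oxygen of 7, and acid work-up frees the phenol. The closest known reaction types are the Petasis–Ferrier rearrangement of cyclic enol acetals to tetrahydropyran-4-ones and the silyl triflate-catalysed Mukaiyama aldol addition of enol silanes to ketals; new is a catechol ketal as the oxocarbenium source with an aryl silyl ether as leaving group. Ring D closes in a 6-(enolendo)-endo-trig mode, which is open to an oxocarbenium ion that can twist out of the arene plane, as in the Petasis–Ferrier case. No stereocentre is formed. The selectivity needed is opening of the ketal toward O3 and not toward O1: both ionizations are reversible, but only the cation on O3 has the nucleophile within reach of a six-membered transition state, whereas the cation on O1 would have to bridge two meta positions and can only re-close. The substrate secures the rest, since 5 has one enolizable carbonyl group, no stereocentre and no other acid-labile group, and TMSOTf kept in excess over the amine should prevent loss of the ketal carbon as an isopropenyl ether.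

Step 4
Reactants: 8 6-bromo-8-hydroxy-2,2-dimethylchroman-4-one
Product: 9 8-(benzyloxy)-6-bromo-2,2-dimethylchroman-4-one
Conditions: BnBr, K2CO3, DMF, rt
Reagents that add atoms: benzyl bromide, BrCc1ccccc1
Why: Williamson ether synthesis on the unhindered, non-chelated phenol gives a benzyl ether that should pass the boron and palladium steps and leave together with the ring A benzyl groups.

Step 5
Reactants: 9 8-(benzyloxy)-6-bromo-2,2-dimethylchroman-4-one
Product: 10 8-(benzyloxy)-2,2-dimethyl-6-(4,4,5,5-tetramethyl-1,3,2-dioxaborolan-2-yl)chroman-4-one
Conditions: B2pin2, PdCl2(dppf), KOAc, 1,4-dioxane, 90 °C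
Reagents that add atoms: bis(pinacolato)diboron, CC1(C)OB(OC1(C)C)B1OC(C)(C)C(C)(C)O1
Why: Miyaura borylation (oxidative addition of the aryl bromide to zerovalent palladium formed in situ, acetate-assisted transmetalation with the diboron, reductive elimination) tolerates the ketone and the benzyl ether.

Step 6
Reactants: 10 8-(benzyloxy)-2,2-dimethyl-6-(4,4,5,5-tetramethyl-1,3,2-dioxaborolan-2-yl)chroman-4-one
Product: 11 [8-(benzyloxy)-2,2-dimethyl-4-oxochroman-6-yl]boronic acid
Conditions: NaIO4, NH4OAc, acetone/H2O, rt
Reagents that add atoms: water, O
Why: Oxidative pinacol ester cleavage: the hydrolysis equilibrium is pulled to the free boronic acid because periodate destroys the released pinacol by glycol cleavage.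

Step 7
Reactants: 12 5,7-dihydroxy-4H-chromen-4-one
Product: 13 5,7-bis(benzyloxy)-4H-chromen-4-one
Conditions: BnBr (3 equiv), K2CO3, DMF, 80 °C
Reagents that add atoms: benzyl bromide, BrCc1ccccc1
Why: Williamson ether synthesis; heating with excess reagent should also alkylate the 5-hydroxyl that is hydrogen-bonded to the carbonyl group.

Step 8
Reactants: 11 [8-(benzyloxy)-2,2-dimethyl-4-oxochroman-6-yl]boronic acid, 13 5,7-bis(benzyloxy)-4H-chromen-4-one
Product: 14 (2S)-5,7-bis(benzyloxy)-2-[8-(benzyloxy)-2,2-dimethyl-4-oxochroman-6-yl]chroman-4-one
Conditions: Pd(OCOCF3)2 (5 mol%), (R)-t-BuPyOX [(R)-4-tert-butyl-2-(pyridin-2-yl)-4,5-dihydrooxazole] (6 mol%), NH4PF6 (30 mol%), H2O (5 equiv), ClCH2CH2Cl, 60 °C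
Reagents that add atoms: none
Why: Asymmetric conjugate addition of an arylboronic acid to a chromone catalysed by cationic divalent palladium: the aryl–palladium species inserts the C2=C3 bond on the enone face left open by the tert-butyl group of the ligand, which should set C2 as S, and protonation of the palladium enolate in the base-free medium avoids retro-oxa-Michael opening of the flavanone.

Step 9
Reactants: 14 (2S)-5,7-bis(benzyloxy)-2-[8-(benzyloxy)-2,2-dimethyl-4-oxochroman-6-yl]chroman-4-one
Product: 15 (2S)-5,7-dihydroxy-2-(8-hydroxy-2,2-dimethyl-4-oxochroman-6-yl)chroman-4-one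
Conditions: H2 (1 atm), Pd/C (palladium on carbon), EtOAc/MeOH, rt
Reagents that add atoms: none
Why: Catalytic hydrogenolysis cleaves the three benzyl aryl ethers under neutral conditions, under which C2 of ring C, having no acidic hydrogen and meeting no base, should keep its configuration.

**Compound list**

1 | 2,2-dimethyl-1,3-benzodioxole | CC1(C)Oc2ccccc2O1 | starting material
2 | (2,2-dimethyl-1,3-benzodioxol-4-yl)lithium | [Li]c1cccc2OC(C)(C)Oc12 | intermediate
3 | lithium 1-(2,2-dimethyl-1,3-benzodioxol-4-yl)-1-[methoxy(methyl)amino]ethanolate | CC(O[Li])(N(C)OC)c1cccc2OC(C)(C)Oc12 | intermediate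
4 | 1-(2,2-dimethyl-1,3-benzodioxol-4-yl)ethanone | CC(=O)c1cccc2OC(C)(C)Oc12 | intermediate
5 | 1-(6-bromo-2,2-dimethyl-1,3-benzodioxol-4-yl)ethanone | CC(=O)c1cc(Br)cc2OC(C)(C)Oc12 | intermediate
6 | {[1-(6-bromo-2,2-dimethyl-1,3-benzodioxol-4-yl)ethenyl]oxy}trimethylsilane | C=C(O[Si](C)(C)C)c1cc(Br)cc2OC(C)(C)Oc12 | intermediate
7 | 6-bromo-2,2-dimethyl-8-[(trimethylsilyl)oxy]chroman-4-one | CC1(C)CC(=O)c2cc(Br)cc(O[Si](C)(C)C)c2O1 | intermediate
8 | 6-bromo-8-hydroxy-2,2-dimethylchroman-4-one | CC1(C)CC(=O)c2cc(Br)cc(O)c2O1 | intermediate
9 | 8-(benzyloxy)-6-bromo-2,2-dimethylchroman-4-one | CC1(C)CC(=O)c2cc(Br)cc(OCc3ccccc3)c2O1 | intermediate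
10 | 8-(benzyloxy)-2,2-dimethyl-6-(4,4,5,5-tetramethyl-1,3,2-dioxaborolan-2-yl)chroman-4-one | CC1(C)CC(=O)c2cc(B3OC(C)(C)C(C)(C)O3)cc(OCc3ccccc3)c2O1 | intermediate
11 | [8-(benzyloxy)-2,2-dimethyl-4-oxochroman-6-yl]boronic acid | CC1(C)CC(=O)c2cc(B(O)O)cc(OCc3ccccc3)c2O1 | intermediate
12 | 5,7-dihydroxy-4H-chromen-4-one | O=c1ccoc2cc(O)cc(O)c12 | starting material
13 | 5,7-bis(benzyloxy)-4H-chromen-4-one | O=c1ccoc2cc(OCc3ccccc3)cc(OCc3ccccc3)c12 | intermediate
14 | (2S)-5,7-bis(benzyloxy)-2-[8-(benzyloxy)-2,2-dimethyl-4-oxochroman-6-yl]chroman-4-one | CC1(C)CC(=O)c2cc([C@@H]3CC(=O)c4c(OCc5ccccc5)cc(OCc5ccccc5)cc4O3)cc(OCc3ccccc3)c2O1 | intermediate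
15 | (2S)-5,7-dihydroxy-2-(8-hydroxy-2,2-dimethyl-4-oxochroman-6-yl)chroman-4-one | CC1(C)CC(=O)c2cc([C@@H]3CC(=O)c4c(O)cc(O)cc4O3)cc(O)c2O1 | target

**Step count and risks**

Total step count: 9. Longest linear sequence: 8 (steps 1–6, 8 and 9; step 7 prepares the ring A/C fragment).

Steps most likely to fail:

1. Step 3 (bears the label "Proposed new method:"). What may go wrong: ionization of the ketal without carbon–carbon bond formation, so that the isopropylidene group is lost by elimination or on work-up, or protodesilylation of the enol silane before the ketal opens. The fallback uses known chemistry, sets out from 5 and returns to the route at 8. The ketal is hydrolysed (2 M HCl, THF, 50 °C) to 1-(5-bromo-2,3-dihydroxyphenyl)ethanone F1. A Kabbe condensation with acetone and pyrrolidine (toluene, reflux, under N2) then builds ring D by enamine aldol condensation and oxa-Michael closure through the hydroxyl ortho to the ketone, which should give 8. In this fallback ring D is closed at the O1–C2 bond after an intermolecular carbon–carbon bond formation.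

2. Step 8. What may go wrong: slow insertion of the electron-rich 5,7-dialkoxychromone with competing protodeboronation, or insufficient facial discrimination by the ligand. The fallback sets out from 11 and 13 and returns at 14. The addition is run without asymmetric induction (Pd(OCOCF3)2, 2,2'-bipyridine, H2O, ClCH2CH2Cl, 60 °C) to give racemic 5,7-bis(benzyloxy)-2-[8-(benzyloxy)-2,2-dimethyl-4-oxochroman-6-yl]chroman-4-one F2. The enantiomers are separated by preparative chromatography on a chiral stationary phase, and the S enantiomer continues as 14. The source of enantiopurity thus changes from catalyst control to resolution.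

3. Step 9. What may go wrong: over-reduction, that is hydrogenolytic opening of the benzylic C2–O1 bond of ring C or reduction of an aryl ketone before the last benzyl ether is gone. The fallback goes from 14 directly to 15 by non-reductive Lewis-acid dealkylation with BCl3 and pentamethylbenzene as cation scavenger (CH2Cl2, –78 °C). This replaces hydrogenolysis by acid-mediated ether cleavage and makes no new compound.

Further compounds
F1 | step 3 | 1-(5-bromo-2,3-dihydroxyphenyl)ethanone | CC(=O)c1cc(Br)cc(O)c1O
F2 | step 8 | racemic 5,7-bis(benzyloxy)-2-[8-(benzyloxy)-2,2-dimethyl-4-oxochroman-6-yl]chroman-4-one | CC1(C)CC(=O)c2cc(C3CC(=O)c4c(OCc5ccccc5)cc(OCc5ccccc5)cc4O3)cc(OCc3ccccc3)c2O1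
F0 | step 9 | none | none
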